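**Strategy.** The oxolane (ring O1–C4–C5–C6–C7) and its exocyclic propargylic bromide at C3 are traced back together to a 2,6-trans-2-ethynyloxan-3-ol, in which the ring oxygen sits on C3 and C7 and C4 carries a free hydroxyl. Activating that hydroxyl lets the ring oxygen shift from C3 to C4 through a bridged oxiranium ion while bromide enters at C3. One operation therefore contracts the six-membered ring, forms the C4–O and C3–Br bonds and sets both stereocentres by double inversion. The step exploits the vicinal C3(Br)–C4(O) pair next to the alkyne C1≡C2. The precursor already holds the C6 acetate, the C9 silyl ether, the C10 bromide and the C12=C13 alkene.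

Key step: step 12

Assumption (remark on the chemistry): chain atoms are numbered C1 (alkyne CH) to C15 in every compound; lactol 8 and acetate 9 are used as anomeric mixtures because both anomers give the same oxocarbenium ion in step 7.
Structure check: oxane 16 and oxolane 19 differ only at C3 and C4, (3R,4S) against (3S,4R), as two inversions require; C6 (R), C7 (R), C9 (S) and C10 (R) are the same in both and in the target.
Design note: the C4 hydroxyl is carried as a C–B bond until the C6 acetate is in place, so the two ring oxygens never have to be told apart. TBS = tert-butyldimethylsilyl.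

Step 1
Reactants: 1 (E)-hept-4-enal
Product: 2 (2R,4E)-2-bromohept-4-enal
Conditions: 4,4-dibromo-2,6-di-tert-butylcyclohexa-2,5-dien-1-one, (R)-2-{bis[3,5-bis(trifluoromethyl)phenyl][(trimethylsilyl)oxy]methyl}pyrrolidine (10 mol%), PhCO2H (10 mol%), CH2Cl2/pentane, −40 °C; cold silica filtration, used at once
Reagents that add atoms: 4,4-dibromo-2,6-di-tert-butylcyclohexa-2,5-dien-1-one, CC(C)(C)C1=CC(Br)(Br)C=C(C(C)(C)C)C1=O
Why: Organocatalytic enamine α-bromination: the bulky silyloxy-diarylmethyl group of the (R)-prolinol ether shields one face of the E-enamine, so the mild Br+ donor, which leaves the isolated alkene alone, should enter from the other face and set C10 as (R).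

Step 2
Reactants: 3 2-acetylfuran; 2 (2R,4E)-2-bromohept-4-enal
Product: 5 (3S,4R,6E)-4-bromo-1-(furan-2-yl)-3-hydroxynon-6-en-1-one, via lithium enolate 4 (not isolated)
Conditions: LiN(i-Pr)2, THF, −78 °C; then 2, −78 °C; AcOH quench at −78 °C
Reagents that add atoms: none
Why: Lithium aldol addition under Cornforth control: the enolate should attack the aldehyde face anti to the C–Br dipole, giving the 1,2-anti bromohydrin and hence the (S) carbinol at C9, and the cold acidic quench keeps the aldolate from closing to an epoxide.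

Step 3
Reactants: 5 anti-bromohydrin aldol adduct
Product: 6 (3S,4R,6E)-4-bromo-3-[(tert-butyldimethylsilyl)oxy]-1-(furan-2-yl)non-6-en-1-one
Conditions: TBSOTf, 2,6-lutidine, CH2Cl2, −78 °C
Reagents that add atoms: tert-butyldimethylsilyl triflate, CC(C)(C)[Si](C)(C)OS(=O)(=O)C(F)(F)F
Why: Silylation with a silyl triflate and a hindered base at low temperature protects the C9 hydroxyl before retro-aldol cleavage or bromohydrin-to-epoxide closure can occur.

Step 4
Reactants: 6 furyl ketone silyl ether
Product: 7 (1R,3S,4R,6E)-4-bromo-3-[(tert-butyldimethylsilyl)oxy]-1-(furan-2-yl)non-6-en-1-ol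
Conditions: RuCl(p-cymene)[(R,R)-TsDPEN] (2 mol%), HCO2H/Et3N (5:2), CH2Cl2, rt
Reagents that add atoms: none
Why: Noyori–Ikariya asymmetric transfer hydrogenation: the (R,R)-TsDPEN ruthenium hydride tells heteroaryl from alkyl and should give the (R) carbinol at C7 under catalyst control, in a mildly acidic medium that spares the β-silyloxy ketone and the bromide.

Step 5
Reactants: 7 (R)-furyl carbinol
Product: 8 (2R)-2-[(2S,3R,5E)-3-bromo-2-[(tert-butyldimethylsilyl)oxy]oct-5-en-1-yl]-6-hydroxy-2H-pyran-3(6H)-one (both C6 anomers)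
Conditions: VO(acac)2 (5 mol%), t-BuOOH, CH2Cl2, 0 °C to rt
Reagents that add atoms: tert-butyl hydroperoxide, CC(C)(C)OO
Why: Achmatowicz rearrangement: hydroxyl-directed vanadium-catalysed oxidation of the furan and ring expansion should give the pyranone lactol with C7 retained, while the remote alkene, which has no directing hydroxyl nearby, is left alone.

Step 6
Reactants: 8 pyranone lactol
Product: 9 (6R)-6-[(2S,3R,5E)-3-bromo-2-[(tert-butyldimethylsilyl)oxy]oct-5-en-1-yl]-5-oxo-5,6-dihydro-2H-pyran-2-yl acetate (anomeric mixture)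
Conditions: Ac2O, pyridine, 4-(dimethylamino)pyridine (cat.), CH2Cl2, 0 °C
Reagents that add atoms: acetic anhydride, CC(=O)OC(C)=O
Why: Acylation of the hemiacetal turns the anomeric hydroxyl into a leaving group, and both anomers can be carried on because they give the same cation.

Step 7
Reactants: 9 anomeric acetate; 10 tributyl[(trimethylsilyl)ethynyl]stannane
Product: 11 (2R,6S)-2-[(2S,3R,5E)-3-bromo-2-[(tert-butyldimethylsilyl)oxy]oct-5-en-1-yl]-6-[(trimethylsilyl)ethynyl]-2H-pyran-3(6H)-one (2,6-trans)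
Conditions: BF3·OEt2, CH2Cl2, −78 to −40 °C
Reagents that add atoms: none
Why: Lewis-acid-promoted C-glycosylation (oxocarbenium alkynylation): BF3 ionises the anomeric acetate and the alkynyl group is transferred from its tin-bearing carbon axially onto the half-chair cation, on the face anti to the pseudo-equatorial C7 side chain, which should give the 2,6-trans pyranone and set C3.

Step 8
Reactants: 11 2,6-trans alkynyl enone
Product: 12 (2R,5S,6S)-2-[(2S,3R,5E)-3-bromo-2-[(tert-butyldimethylsilyl)oxy]oct-5-en-1-yl]-5-(4,4,5,5-tetramethyl-1,3,2-dioxaborolan-2-yl)-6-[(trimethylsilyl)ethynyl]oxan-3-one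
Conditions: B2pin2, CuCl (5 mol%), bis[2-(diphenylphosphino)phenyl] ether (5 mol%), NaOt-Bu (10 mol%), MeOH (2 equiv), THF, 0 °C to rt
Reagents that add atoms: bis(pinacolato)diboron, CC1(C)OB(OC1(C)C)B1OC(C)(C)C(C)(C)O1
Why: Copper-catalysed conjugate borylation of a cyclic enone: the nucleophilic copper–boryl species should add to C4 on the face opposite the neighbouring alkynyl group and methanol protonates the enolate, so C4 carries a C–B bond cis to the C7 side chain as a masked hydroxyl that cannot be confused with the C6 oxygen.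

Step 9
Reactants: 12 β-boryl ketone
Product: 14 (2R,3R,5S,6S)-2-[(2S,3R,5E)-3-bromo-2-[(tert-butyldimethylsilyl)oxy]oct-5-en-1-yl]-6-ethynyl-5-(4,4,5,5-tetramethyl-1,3,2-dioxaborolan-2-yl)oxan-3-ol, via silylalkyne alcohol 13 (not isolated)
Conditions: LiBH(s-Bu)3, THF, −78 °C; then MeOH, K2CO3 (cat.), −78 °C to rt
Reagents that add atoms: none
Why: In the chair with the C7 side chain equatorial the C4 boryl group is axial and blocks axial hydride delivery, so the bulky borohydride should attack equatorially and give the axial (R) alcohol at C6, cis to the side chain, after which methoxide in methanol cleaves the C(sp)–Si bond (protodesilylation).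

Step 10
Reactants: 14 boryl alcohol with free alkyne
Product: 15 (2R,3R,5S,6S)-2-[(2S,3R,5E)-3-bromo-2-[(tert-butyldimethylsilyl)oxy]oct-5-en-1-yl]-6-ethynyl-5-(4,4,5,5-tetramethyl-1,3,2-dioxaborolan-2-yl)oxan-3-yl acetate
Conditions: Ac2O, pyridine, 4-(dimethylamino)pyridine (cat.), CH2Cl2, rt
Reagents that add atoms: acetic anhydride, CC(=O)OC(C)=O
Why: Acetylation of the only free hydroxyl places the acetate on C6 without any selectivity problem, and the pinacol boronate is inert to these conditions.

Step 11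
Reactants: 15 boryl acetate
Product: 16 (2R,3R,5S,6R)-2-[(2S,3R,5E)-3-bromo-2-[(tert-butyldimethylsilyl)oxy]oct-5-en-1-yl]-6-ethynyl-5-hydroxyoxan-3-yl acetate (ring O on C3 and C7; C4–OH trans to ethynyl)
Conditions: NaBO3·4H2O, THF/H2O, 0 °C to rt, short contact
Reagents that add atoms: sodium perborate tetrahydrate, [Na+].[O-]OB=O.O.O.O.O
Why: Oxidation of the secondary boronate (1,2-shift of C4 from boron to oxygen) goes with retention and should give the C4 hydroxyl trans to the ethynyl group, and cold, weakly basic perborate is chosen so that the acetate neither hydrolyses nor moves to the new 1,3-cis hydroxyl.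

Step 12
Reactants: 16 2,6-trans-2-ethynyloxan-3-ol
Product: 19 (2R,3R,5R)-2-[(2S,3R,5E)-3-bromo-2-[(tert-butyldimethylsilyl)oxy]oct-5-en-1-yl]-5-[(1S)-1-bromoprop-2-yn-1-yl]oxolan-3-yl acetate, via C4 triflate 17 (not isolated), via oxiranium ion 18 (not isolated)
Conditions: Tf2O, 2,6-di-tert-butyl-4-methylpyridine, CH2Cl2, −78 °C; then Bu4NBr (2 equiv), −78 to −30 °C, cold quench
Reagents that add atoms: tetrabutylammonium bromide, CCCC[N+](CCCC)(CCCC)CCCC.[Br-]
Why: Proposed new method: in the chair that keeps ethynyl and acetate equatorial the C4 triflate is equatorial and antiperiplanar to the ring O–C3 bond, so the ring oxygen should displace it from the rear to give a 1-oxoniabicyclo[3.1.0]hexane ion, which bromide then opens at the propargylic carbon C3 with cleavage of O–C3. The nearest precedents are the deaminative contraction of 2-amino-2-deoxy-pyranosides to 2,5-anhydro sugars, the solvolytic contraction of pyranosides whose equatorial leaving group neighbours the ring oxygen, and interconversions of six- and five-membered cyclic ethers through oxiranium ions; capture at a propargylic terminus by external bromide has not been shown. The oxolane is completed by the 3-exo-tet attack of the ring oxygen on C4 and not by a direct five-membered closure, and the six-membered ring is lost when bromide breaks O–C3. C4 (R) is fixed by that intramolecular backside displacement and C3 (S) by the SN2 opening, so both new stereocentres derive from the 2,3-trans relationship of 16 through two inversions. The step needs opening at C3 and not at C4, and no interference from the C6 acetate, which is cis-1,3 to the triflate and cannot displace it but could open the oxiranium ion at C4; the alkynyl group activates C3 towards substitution, and a non-nucleophilic pyridine base together with bromide added cold before ionisation should favour the intermolecular path. Bromide is held near 2 equivalents and the mixture is quenched cold so that the propargylic bromide is not epimerised by halide exchange.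

Step 13
Reactants: 19 C9 silyl ether of the target
Product: 20 (2R,3R,5R)-2-[(2S,3R,5E)-3-bromo-2-hydroxyoct-5-en-1-yl]-5-[(1S)-1-bromoprop-2-yn-1-yl]oxolan-3-yl acetate (target)
Conditions: HF·pyridine, THF, 0 °C to rt
Reagents that add atoms: none
Why: Acidic fluoride cleaves the silyl ether without forming an alkoxide next to C10–Br, so no epoxide should form; the pyridine is protonated and does not alkylate at the propargylic bromide, and acetate, alkyne and alkene are inert.

**Compound list**

1 | (E)-hept-4-enal | CC/C=C/CCC=O | starting material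
2 | (2R,4E)-2-bromohept-4-enal | O=C[C@H](Br)C/C=C/CC | intermediate
3 | 2-acetylfuran | CC(=O)c1ccco1 | starting material
4 | lithium 1-(furan-2-yl)ethenolate | [Li+].[O-]C(=C)c1ccco1 | intermediate
5 | (3S,4R,6E)-4-bromo-1-(furan-2-yl)-3-hydroxynon-6-en-1-one | O=C(C[C@H](O)[C@H](Br)C/C=C/CC)c1ccco1 | intermediate
6 | (3S,4R,6E)-4-bromo-3-[(tert-butyldimethylsilyl)oxy]-1-(furan-2-yl)non-6-en-1-one | O=C(C[C@H](O[Si](C)(C)C(C)(C)C)[C@H](Br)C/C=C/CC)c1ccco1 | intermediate
7 | (1R,3S,4R,6E)-4-bromo-3-[(tert-butyldimethylsilyl)oxy]-1-(furan-2-yl)non-6-en-1-ol | O[C@H](C[C@H](O[Si](C)(C)C(C)(C)C)[C@H](Br)C/C=C/CC)c1ccco1 | intermediate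
8 | (2R)-2-[(2S,3R,5E)-3-bromo-2-[(tert-butyldimethylsilyl)oxy]oct-5-en-1-yl]-6-hydroxy-2H-pyran-3(6H)-one, both C6 anomers | O=C1C=CC(O)O[C@@H]1C[C@H](O[Si](C)(C)C(C)(C)C)[C@H](Br)C/C=C/CC | intermediate
9 | (6R)-6-[(2S,3R,5E)-3-bromo-2-[(tert-butyldimethylsilyl)oxy]oct-5-en-1-yl]-5-oxo-5,6-dihydro-2H-pyran-2-yl acetate, anomeric mixture | O=C1C=CC(OC(C)=O)O[C@@H]1C[C@H](O[Si](C)(C)C(C)(C)C)[C@H](Br)C/C=C/CC | intermediate
10 | tributyl[(trimethylsilyl)ethynyl]stannane | CCCC[Sn](CCCC)(CCCC)C#C[Si](C)(C)C | starting material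
11 | (2R,6S)-2-[(2S,3R,5E)-3-bromo-2-[(tert-butyldimethylsilyl)oxy]oct-5-en-1-yl]-6-[(trimethylsilyl)ethynyl]-2H-pyran-3(6H)-one | C[Si](C)(C)C#C[C@@H]1C=CC(=O)[C@@H](C[C@H](O[Si](C)(C)C(C)(C)C)[C@H](Br)C/C=C/CC)O1 | intermediate
12 | (2R,5S,6S)-2-[(2S,3R,5E)-3-bromo-2-[(tert-butyldimethylsilyl)oxy]oct-5-en-1-yl]-5-(4,4,5,5-tetramethyl-1,3,2-dioxaborolan-2-yl)-6-[(trimethylsilyl)ethynyl]oxan-3-one | C[Si](C)(C)C#C[C@@H]1[C@@H](B2OC(C)(C)C(C)(C)O2)CC(=O)[C@@H](C[C@H](O[Si](C)(C)C(C)(C)C)[C@H](Br)C/C=C/CC)O1 | intermediate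
13 | (2R,3R,5S,6S)-2-[(2S,3R,5E)-3-bromo-2-[(tert-butyldimethylsilyl)oxy]oct-5-en-1-yl]-5-(4,4,5,5-tetramethyl-1,3,2-dioxaborolan-2-yl)-6-[(trimethylsilyl)ethynyl]oxan-3-ol | C[Si](C)(C)C#C[C@@H]1[C@@H](B2OC(C)(C)C(C)(C)O2)C[C@@H](O)[C@@H](C[C@H](O[Si](C)(C)C(C)(C)C)[C@H](Br)C/C=C/CC)O1 | intermediate
14 | (2R,3R,5S,6S)-2-[(2S,3R,5E)-3-bromo-2-[(tert-butyldimethylsilyl)oxy]oct-5-en-1-yl]-6-ethynyl-5-(4,4,5,5-tetramethyl-1,3,2-dioxaborolan-2-yl)oxan-3-ol | C#C[C@@H]1[C@@H](B2OC(C)(C)C(C)(C)O2)C[C@@H](O)[C@@H](C[C@H](O[Si](C)(C)C(C)(C)C)[C@H](Br)C/C=C/CC)O1 | intermediate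
15 | (2R,3R,5S,6S)-2-[(2S,3R,5E)-3-bromo-2-[(tert-butyldimethylsilyl)oxy]oct-5-en-1-yl]-6-ethynyl-5-(4,4,5,5-tetramethyl-1,3,2-dioxaborolan-2-yl)oxan-3-yl acetate | C#C[C@@H]1[C@@H](B2OC(C)(C)C(C)(C)O2)C[C@@H](OC(C)=O)[C@@H](C[C@H](O[Si](C)(C)C(C)(C)C)[C@H](Br)C/C=C/CC)O1 | intermediate
16 | (2R,3R,5S,6R)-2-[(2S,3R,5E)-3-bromo-2-[(tert-butyldimethylsilyl)oxy]oct-5-en-1-yl]-6-ethynyl-5-hydroxyoxan-3-yl acetate (chain numbering 3R,4S,6R,7R,9S,10R) | C#C[C@@H]1[C@@H](O)C[C@@H](OC(C)=O)[C@@H](C[C@H](O[Si](C)(C)C(C)(C)C)[C@H](Br)C/C=C/CC)O1 | intermediate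
17 | (2R,3R,5S,6R)-2-[(2S,3R,5E)-3-bromo-2-[(tert-butyldimethylsilyl)oxy]oct-5-en-1-yl]-6-ethynyl-5-[(trifluoromethanesulfonyl)oxy]oxan-3-yl acetate | C#C[C@@H]1[C@@H](OS(=O)(=O)C(F)(F)F)C[C@@H](OC(C)=O)[C@@H](C[C@H](O[Si](C)(C)C(C)(C)C)[C@H](Br)C/C=C/CC)O1 | intermediate
18 | bicyclic oxiranium (1-oxoniabicyclo[3.1.0]hexane) triflate: ring oxygen bonded to C3, C4 and C7, C3 as in 16, C4 inverted | C#C[C@@H]1[C@H]2C[C@@H](OC(C)=O)[C@@H](C[C@H](O[Si](C)(C)C(C)(C)C)[C@H](Br)C/C=C/CC)[O+]12.[O-]S(=O)(=O)C(F)(F)F | intermediate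
19 | (2R,3R,5R)-2-[(2S,3R,5E)-3-bromo-2-[(tert-butyldimethylsilyl)oxy]oct-5-en-1-yl]-5-[(1S)-1-bromoprop-2-yn-1-yl]oxolan-3-yl acetate | C#C[C@H](Br)[C@H]1C[C@@H](OC(C)=O)[C@@H](C[C@H](O[Si](C)(C)C(C)(C)C)[C@H](Br)C/C=C/CC)O1 | intermediate
20 | (2R,3R,5R)-2-[(2S,3R,5E)-3-bromo-2-hydroxyoct-5-en-1-yl]-5-[(1S)-1-bromoprop-2-yn-1-yl]oxolan-3-yl acetate | C#C[C@H](Br)[C@H]1C[C@@H](OC(C)=O)[C@@H](C[C@H](O)[C@H](Br)C/C=C/CC)O1 | target

**Step count and risks**

Total steps: 13. Longest linear sequence: 13 steps (1 to 20); 3 and 10 enter as purchased materials.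

Steps most likely to fail:

1. Step 12 (ring contraction). Several processes could divert it:
 - bromide opening of the oxiranium ion at C4, or direct displacement of the triflate at C4, which would leave a pyranyl bromide;
 - opening of the oxiranium ion at C4 by the C6 acetate;
 - reaction through the other chair, in which the triflate is axial and anti to the alkynyl group, leading to a 1,2-shift of that group or to elimination;
 - bromide exchange at C3 with loss of configuration.

 Fallback: it sets out from 16 and comes back at 19, using only established reaction types and the same two inversions in the opposite order. Me2BBr (CH2Cl2, −78 to 0 °C) would cleave the oxane at the activated propargylic C3–O bond with inversion to give the acyclic bromo diol F1. K2CO3 in acetone at 0 °C would close the syn bromohydrin to the cis-alkynyl epoxide F2; the base step is kept short and cold because the C6 acetate sits next to the freed C7 hydroxyl. Catalytic (+)-10-camphorsulfonic acid in CH2Cl2 would then bring about the 5-exo opening of the epoxide at C4 by the C7 hydroxyl, the mode expected for an uncomplexed alkynyl epoxide, to give the oxolane propargylic alcohol F3 with a (3R) carbinol. Appel bromination (CBr4, PPh3, CH2Cl2, 0 °C) with inversion would convert F3 into 19.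

2. Step 2 (aldol with the α-bromo aldehyde). Enolisation and racemisation of 2 by the basic enolate, loss of HBr to a conjugated dienal, closure of the lithium aldolate to an epoxide, or erosion of the anti selectivity could each lower the outcome.

 Fallback: it sets out from 3 (with 2) and comes back at 5, replacing the basic metal enolate by a neutral enol silane in a Lewis-acid-promoted open transition state. TMSOTf and Et3N (CH2Cl2, 0 °C) would convert 3 into the silyl enol ether F4. A Mukaiyama aldol addition of F4 to 2 (BF3·OEt2, CH2Cl2, −78 °C) should give the same anti adduct 5 under polar Felkin–Anh/Cornforth control, with no base present at any point.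

3. Step 7 (C-ethynylation). The electron-poor oxocarbenium ion could be captured intramolecularly by the C9 silyl ether oxygen on the face cis to the side chain (bridged ketal formation), could react sluggishly with the alkynyl donor, or could be attacked with poor facial selectivity.

 Fallback: it sets out from 9 and comes back at 11, moving the alkynylation to the better stabilised allylic oxocarbenium ion of a Ferrier-type substrate. Luche reduction (NaBH4, CeCl3·7H2O, MeOH, −78 °C) would give the allylic alcohol F5, mainly trans to the side chain; its configuration is irrelevant because the carbinol is re-oxidised. Acetylation (Ac2O, pyridine) would give the diacetate F6. Ferrier-type C-alkynylation with 10 (TMSOTf, CH2Cl2, −78 to −20 °C) should give the 2,6-trans alkynyl dihydropyranyl acetate F7. i-Bu2AlH (CH2Cl2, −78 °C) would remove the acetate to give the allylic alcohol F8, and Dess–Martin oxidation would return enone 11.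

Further compounds
F1 | step 12 | (3S,4S,6R,7R,9S,10R,12E)-3,10-dibromo-9-[(tert-butyldimethylsilyl)oxy]-4,7-dihydroxypentadec-12-en-1-yn-6-yl acetate | C#C[C@H](Br)[C@@H](O)C[C@@H](OC(C)=O)[C@@H](C[C@H](O[Si](C)(C)C(C)(C)C)[C@H](Br)C/C=C/CC)O
F2 | step 12 | (2R,3R,5S,6R,8E)-6-bromo-5-[(tert-butyldimethylsilyl)oxy]-1-[(2S,3R)-3-ethynyloxiran-2-yl]-3-hydroxyundec-8-en-2-yl acetate (cis-epoxide) | C#C[C@H]1O[C@H]1C[C@@H](OC(C)=O)[C@@H](C[C@H](O[Si](C)(C)C(C)(C)C)[C@H](Br)C/C=C/CC)O
F3 | step 12 | (2R,3R,5R)-2-[(2S,3R,5E)-3-bromo-2-[(tert-butyldimethylsilyl)oxy]oct-5-en-1-yl]-5-[(1R)-1-hydroxyprop-2-yn-1-yl]oxolan-3-yl acetate | C#C[C@@H](O)[C@H]1C[C@@H](OC(C)=O)[C@@H](C[C@H](O[Si](C)(C)C(C)(C)C)[C@H](Br)C/C=C/CC)O1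
F4 | step 2 | {[1-(furan-2-yl)ethenyl]oxy}trimethylsilane | C=C(O[Si](C)(C)C)c1ccco1
F5 | step 7 | (2R,3S)-2-[(2S,3R,5E)-3-bromo-2-[(tert-butyldimethylsilyl)oxy]oct-5-en-1-yl]-3-hydroxy-3,6-dihydro-2H-pyran-6-yl acetate, anomeric mixture | CC(=O)OC1C=C[C@H](O)[C@@H](C[C@H](O[Si](C)(C)C(C)(C)C)[C@H](Br)C/C=C/CC)O1
F6 | step 7 | (2R,3S)-2-[(2S,3R,5E)-3-bromo-2-[(tert-butyldimethylsilyl)oxy]oct-5-en-1-yl]-3,6-dihydro-2H-pyran-3,6-diyl diacetate, anomeric mixture | CC(=O)OC1C=C[C@H](OC(C)=O)[C@@H](C[C@H](O[Si](C)(C)C(C)(C)C)[C@H](Br)C/C=C/CC)O1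
F7 | step 7 | (2R,3S,6S)-2-[(2S,3R,5E)-3-bromo-2-[(tert-butyldimethylsilyl)oxy]oct-5-en-1-yl]-6-[(trimethylsilyl)ethynyl]-3,6-dihydro-2H-pyran-3-yl acetate | C[Si](C)(C)C#C[C@@H]1C=C[C@H](OC(C)=O)[C@@H](C[C@H](O[Si](C)(C)C(C)(C)C)[C@H](Br)C/C=C/CC)O1
F8 | step 7 | (2R,3S,6S)-2-[(2S,3R,5E)-3-bromo-2-[(tert-butyldimethylsilyl)oxy]oct-5-en-1-yl]-6-[(trimethylsilyl)ethynyl]-3,6-dihydro-2H-pyran-3-ol | C[Si](C)(C)C#C[C@@H]1C=C[C@H](O)[C@@H](C[C@H](O[Si](C)(C)C(C)(C)C)[C@H](Br)C/C=C/CC)O1
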